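**The question.** You asked for a quick number: which of Z, X, G and L leads in flasks eta and gamma at 2.5 h, and what it holds as a fraction of the G charged.

all flasks: G 0.011 M

| flask | Z | remark | time |
|---|---|---|---|
| blue | 1 mM | run made earlier |  |
| grey | 1.7 mM | run made earlier |  |
| teal | 2 mM | run made earlier |  |
| eta | 1.10 mM |  | 2.5 h |
| gamma | 2.20 mM |  | 2.5 h |

| run | time / min | G / % | Z / % | L / % | X / % |
|---|---|---|---|---|---|
| blue | 25.0 | 42 | 59 | 4 | 0 |
| blue | 50.0 | 7 | 81 | 17 | 4 |
| blue | 80.0 | 2 | 69 | 33 | 12 |
| blue | 120 | 0 | 48 | 44 | 16 |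
| grey | 12.0 | 69 | 43 | 5 | 2 |
| grey | 40.0 | 8 | 87 | 16 | 5 |
| grey | 60.0 | 1 | 79 | 27 | 9 |
| grey | 120 | 0 | 47 | 52 | 16 |
| teal | 25.0 | 24 | 84 | 10 | 4 |
| teal | 50.0 | 3 | 88 | 25 | 6 |
| teal | 80.0 | 3 | 72 | 36 | 9 |
| teal | 120 | 0 | 47 | 52 | 19 |

(standard deviation of a reading: 1.5 percentage points)

1. which of these there is most of at the end, counted by the G in it, eta (Z / X / G / L)
2. which of these there is most of at the end, counted by the G in it, gamma (Z / X / G / L)
3. how much there is at the end of the one of these that leads, in percent of the G charged: eta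
4. how much there is at the end of the one of these that leads, in percent of the G charged: gamma

- for Z the D are counted in
- as a solid, counted per litre of solution: D
- what was read earlier has a scatter of 1.5 percentage points, one standard deviation
- reactions considered so far: G + Z -> 2 Z; G -> Z; D <-> Z; Z -> X; Z <-> L

**Drain time.** I treated the flask as a tank emptying after its feed stops. In the teal run G was down to 3% at 50.0 min, and Z then fell from 88% to 47% by 120 min. That gave 112 min as the drain time, the time in which Z falls by a factor of e once G has stopped feeding it.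

**My reckoning.** The last teal readings also gave L a share of 73.2% of what had left Z, a selectivity. The readings summed to the charge plus the Z seed, so I took totals of 110% for eta and 120% for gamma. Draining for the last 30.0 min from the blue reading gave eta Z 36.7% and L 53.7%. From the teal reading, gamma came to Z 35.9% and L 61.6%. In this reckoning of mine L stood above Z in both flasks.

**Your forecast.** It gave L at 54% for eta and L at 62% for gamma, noting that “L already equals or exceeds Z”.

**The result.** Eta ended with L 54.6% and Z 37.9%; gamma ended with L 61.1% and Z 39.3%.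

    G + Z → 2 Z (k = 0.171 M⁻¹ s⁻¹)
    G → Z (k = 1.40 × 10⁻⁶ s⁻¹)
    D ⇌ Z, rate k3*(cs3 - [Z]) while solid is left; crystals form when [Z] > cs3 (solubility = 9.60 mM, k = 6.70 × 10⁻⁴ s⁻¹)
    Z → X (k = 3.38 × 10⁻⁵ s⁻¹)
    Z ⇌ L (K = 28.3, k = 1.07 × 10⁻⁴ s⁻¹)

**Why gamma leads.** Gamma's L stood above eta's by 6.5 percentage points because gamma was charged with more Z; gamma with eta's Z charge gave 54.6%. Starting from gamma's Z of 72.6% at 1.25 h, the drain time gave 37.2% at 2.5 h, where gamma held 39.3%. Carried on to a later reading of gamma at 4.00 h, it gave Z 17.5% and L 75.0%, and gamma then held Z 19.4% and L 75.9%.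

The runs come from a simulation for an exercise, and the scatter is random.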